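Early on nothing shows at 45 °C: the south flask reads 0% at 15.0 d, and so does the south-west flask. At 60.0 d the south flask reads 3.2% and the south-west flask 3.1%, although the south-west flask carries twice the loading of precatalyst. A rate that follows the loading should differ between these flasks, so the numbers seem not to go together.

| flask | substrate | reagent | precatalyst | temperature | remark | time |
|---|---|---|---|---|---|---|
| south | 0.34 M | 1 equiv | 0.2 mol% | 45 °C | run made earlier |  |
| north-east | 0.53 M | 1 equiv | 0.2 mol% | 80 °C | run made earlier |  |
| south-west | 0.24 M | 1 equiv | 0.4 mol% | 45 °C | run made earlier |  |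
| grey | 0.24 M | 1.00 equiv | 0.2 mol% |  | at 110 °C until 8.0 d, from then on at 50 °C | 10 d |
| green | 0.24 M | 1.00 equiv | 0.2 mol% | 80 °C |  | 10 d |
| violet | 0.24 M | 1.00 equiv | 0.2 mol% | 110 °C |  | 10 d |
| teal | 0.24 M | 1.00 equiv | 0.2 mol% | 50 °C |  | 10 d |

| run | time / d | target / % |
|---|---|---|
| south | 4.00 | 0 |
| south | 10.0 | 0.7 |
| south | 15.0 | 0 |
| south | 30.0 | 0.6 |
| south | 50.0 | 2.4 |
| south | 60.0 | 3.2 |
| north-east | 1.67 | 3.9 |
| north-east | 3.00 | 11.7 |
| north-east | 5.00 | 32.3 |
| north-east | 6.00 | 43.2 |
| north-east | 8.00 | 52.6 |
| north-east | 10.0 | 63.0 |
| north-east | 12.0 | 71.1 |
| south-west | 15.0 | 0 |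
| south-west | 30.0 | 1.5 |
| south-west | 50.0 | 3.3 |
| south-west | 60.0 | 3.1 |

(readings scatter by 1 percentage point)

- candidate steps: substrate + free catalyst <-> free catalyst + open intermediate; free catalyst + open intermediate <-> catalyst intermediate; reagent + catalyst intermediate -> free catalyst + target; precatalyst -> free catalyst

* the flask that comes out highest in amount of target, in percent of the substrate charged, or "all alike" when all lie within 1.5 percentage points (grey / green / violet / teal / all alike)
* target at the end, in percent of the substrate charged, grey
* target at the end, in percent of the substrate charged, green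
* target at the end, in percent of the substrate charged, violet
* target at the end, in percent of the substrate charged, teal

I clear this up from the candidate steps. If free catalyst is the resting state of the round, target forms at a rate that goes with c(free catalyst), c(open intermediate) and c(reagent). At one equivalent of reagent, the percent gained per day then goes with the loading times the square of the substrate concentration, and I call this product the push. The push of the south-west flask over that of the south flask is 0.997, so in this reckoning, which takes the catalyst as awake and the open intermediate as a fixed share of the substrate, the smaller charge offsets the larger loading; but each reading is good to 1 percentage point on a value near 3.2%, so the pair shows the two flasks to be of like size and does not tell a ratio of one from a ratio well above it.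

Grey, green, violet and teal carry one charge, so the push separates none of them, but it does set green against the north-east run at the same 80 °C. The push ratio, north-east over green, is 4.88. The north-east run climbs 0.103 d⁻¹ of its charge between 3.00 d and 5.00 d. I divide that slope by the ratio and count the time after 1.67 d as working time, which gives green 17.6%.

The forecast says 27% for green, above my figure, with 96% for grey, 97% for violet and 0.1% for teal, and it names violet highest: “so violet is nearly complete”.

The flasks give 46.5% in grey, 26.5% in green, 51.9% in violet and 0.0104% in teal, so violet is highest.

    substrate + free catalyst ⇌ free catalyst + open intermediate (K = 0.990, k = 48.0 L mol⁻¹ h⁻¹, Ea = 65.0 kJ mol⁻¹, ΔH = −54.0 kJ mol⁻¹)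
    free catalyst + open intermediate ⇌ catalyst intermediate (K = 1.50 L mol⁻¹, k = 410 L mol⁻¹ h⁻¹, Ea = 64.0 kJ mol⁻¹, ΔH = −30.0 kJ mol⁻¹)
    reagent + catalyst intermediate → free catalyst + target (k = 39.0 L mol⁻¹ h⁻¹, Ea = 80.0 kJ mol⁻¹)
    precatalyst → free catalyst (k = 0.0110 h⁻¹, Ea = 118 kJ mol⁻¹)
    (constants at 80 °C)

Violet stops short at 51.9% because the reverse step of catalyst intermediate and the time allowed act together: without that reverse step violet gives >99.9%, and by 100 d it gives 91.9%. The north-east slope is 3.23 times green's mean rate, against a push ratio of 4.88. The neighbour of grey charged with 0.060 M of substrate has its push cut by a factor of 16.0, and its target falls from 46.5% to 5.22%, a factor of 8.91.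

(The data stem from a simulated flask with constants of no real substance, noise included.)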